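**Plan**

- Feature: ring A of the flavone (C4a, C5, C6, C7, C8, C8a) is an acylphloroglucinol. Oxygen sits on C5, C7 and C8a, and the methoxy groups sit on C6 and C8, the carbons that derive from chain methylenes. A folded 2,4-dimethoxy-3,5,7-trioxo ester therefore already holds every atom of ring A.
- Retrosynthesis: cut the two B-ring benzyl ethers and the C7 O–methyl bond, then O1–C2 (ring C), then C4a–C5 (ring A, Claisen), then chain bonds C6–C7, C4–C5 and C2–C3 of the trioxo ester, and C8=C9 of the cinnamoyl unit.
- Forward: ring B comes from 4-O-methylgallate. The chain is joined by Claisen self-condensation, dianion acetylation and trianion cinnamoylation. Ring A closes first (step 8), ring C second (step 9).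
- Stereochemistry: the target has no stereocentre. The E-alkene from the Horner–Wadsworth–Emmons step is consumed when ring C forms, and the chain CH(OMe) centres are carried as mixtures and become aromatic carbons.

Key step: step 8

Remark on the chemistry: Gardenin E is achiral, so "single enantiomer" is taken to mean the one constitution drawn. Compounds 8, 10 and 11 are used as mixtures of epimers and keto–enol forms.

**Route**

Step 1
Reactants: 1 methyl 3,5-dihydroxy-4-methoxybenzoate
Product: 2 methyl 3,5-bis(benzyloxy)-4-methoxybenzoate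
Conditions: BnBr (2.4 equiv), K2CO3, DMF, 60 °C
Reagents that add atoms: benzyl bromide, BrCc1ccccc1
Why: Williamson ether synthesis; both phenoxides are alkylated by the benzylic bromide while the ester and the aryl methyl ether are inert to carbonate.

Step 2
Reactants: 2 methyl 3,5-bis(benzyloxy)-4-methoxybenzoate
Product: 3 [3,5-bis(benzyloxy)-4-methoxyphenyl]methanol
Conditions: LiAlH4, THF, 0 °C → rt; Fieser work-up
Reagents that add atoms: none
Why: Hydride reduction of an aryl ester to the benzylic alcohol; aryl benzyl and methyl ethers do not react with LiAlH4.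

Step 3
Reactants: 3 [3,5-bis(benzyloxy)-4-methoxyphenyl]methanol
Product: 4 3,5-bis(benzyloxy)-4-methoxybenzaldehyde
Conditions: activated MnO2 (excess), CH2Cl2, rt
Reagents that add atoms: none
Why: MnO2 oxidation is selective for benzylic alcohols and stops at the aldehyde.

Step 4
Reactants: 4 3,5-bis(benzyloxy)-4-methoxybenzaldehyde; 5 diethyl [2-(methoxy(methyl)amino)-2-oxoethyl]phosphonate
Product: 6 (E)-3-[3,5-bis(benzyloxy)-4-methoxyphenyl]-N-methoxy-N-methylprop-2-enamide
Conditions: NaH, THF, 0 °C → rt
Reagents that add atoms: none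
Why: Horner–Wadsworth–Emmons olefination with an amide-stabilised phosphonate should give the E-alkene under thermodynamic control and delivers the cinnamoyl unit directly as its Weinreb amide.

Step 5
Reactants: 7 methyl methoxyacetate (two molecules)
Product: 8 methyl 2,4-dimethoxy-3-oxobutanoate (racemic, keto–enol mixture)
Conditions: NaH (0.55 equiv per ester), THF, reflux; cold dil. HCl
Reagents that add atoms: none
Why: Claisen self-condensation of an α-alkoxy ester, driven to completion by deprotonation of the β-keto ester formed.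

Step 6
Reactants: 8 methyl 2,4-dimethoxy-3-oxobutanoate; 9 N-methoxy-N-methylacetamide
Product: 10 methyl 2,4-dimethoxy-3,5-dioxohexanoate (mixture of epimers and enol forms)
Conditions: LDA (2.2 equiv), THF, −78 → 0 °C; then 9, −78 → 0 °C; cold dil. HCl
Reagents that add atoms: none
Why: Weiler dianion acylation; the γ-carbanion at the methoxymethylene carbon is the more nucleophilic site and adds to the Weinreb amide, whose chelated tetrahedral adduct persists until the quench, so the acidic product cannot protonate unreacted dianion.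

Step 7
Reactants: 10 methyl 2,4-dimethoxy-3,5-dioxohexanoate; 6 (E)-3-[3,5-bis(benzyloxy)-4-methoxyphenyl]-N-methoxy-N-methylprop-2-enamide
Product: 11 methyl (E)-9-[3,5-bis(benzyloxy)-4-methoxyphenyl]-2,4-dimethoxy-3,5,7-trioxonon-8-enoate (mixture of epimers and enol forms)
Conditions: 10 (1.5 equiv), LDA (3.3 equiv per 10), THF, −78 → 0 °C; then 6, −78 → −20 °C; cold dil. HCl to pH 4, no heating on isolation
Reagents that add atoms: none
Why: Polyanion acylation of a β,δ-diketo ester; the last-formed and most basic carbanion of the trianion, at the terminal methyl carbon, should add 1,2 to the Weinreb amide, and the stable chelate prevents a second addition.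

Step 8
Reactants: 11 methyl (E)-9-[3,5-bis(benzyloxy)-4-methoxyphenyl]-2,4-dimethoxy-3,5,7-trioxonon-8-enoate
Product: 13 (E)-3-[3,5-bis(benzyloxy)-4-methoxyphenyl]-1-(2,4,6-trihydroxy-3,5-dimethoxyphenyl)prop-2-en-1-one, via cyclohexanetrione tautomer 12 (not isolated)
Conditions: NaOMe (5 equiv), degassed MeOH, Ar, 0 °C → rt; cold dil. HCl to pH 4
Reagents that add atoms: none
Why: Proposed new method: excess methoxide should turn 11 into a polyenolate in which the C3, C5 and C7 ketones are masked as enolates, so the carbanion at the unsubstituted C6 methylene adds to the only free carbonyl, the C1 ester, methoxide leaves, and the triketone 12 tautomerises to the aromatic phloroglucinol 13, the new bond being the future C4a–C5 bond of the flavone. The closest known reaction type is the hydroxide- or alkoxide-induced Claisen cyclisation of 3,5,7-trioxoalkanoic esters to acylphloroglucinols, the chemical counterpart of chalcone synthase, which has not been run with alkoxy groups on C2 and C4. Ring A closes in the 6-(enolendo)-exo-trig mode. No stereocentre is formed, and the two epimeric CH(OMe) centres become aromatic carbons. The step needs C-acylation by C6 in preference to aldol closure, lactonisation and oxa-Michael addition: the aldol alternative (C2 onto C7) would make a quaternary C2 that cannot aromatise and so reverts, C4 reaches no carbonyl through a six-membered ring, and the O-acylation and conjugate-addition products are reopened by methoxide, so that only the irreversible aromatisation to 13 drains the equilibria.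

Step 9
Reactants: 13 (E)-3-[3,5-bis(benzyloxy)-4-methoxyphenyl]-1-(2,4,6-trihydroxy-3,5-dimethoxyphenyl)prop-2-en-1-one
Product: 15 2-[3,5-bis(benzyloxy)-4-methoxyphenyl]-5,7-dihydroxy-6,8-dimethoxy-4H-chromen-4-one, via flavanone 14 (not isolated)
Conditions: I2 (10 mol %), DMSO, 110 °C
Reagents that add atoms: none
Why: Iodine-mediated oxidative cyclisation of a 2'-hydroxychalcone (6-endo oxa-Michael closure to 14, then α-iodination and loss of HI, with DMSO regenerating iodine); ring A is symmetric about the acyl axis so either ortho hydroxyl gives the same flavone, C6 and C8 are blocked against iodination, and any 14 already formed during the work-up of step 8 follows the same path.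

Step 10
Reactants: 15 2-[3,5-bis(benzyloxy)-4-methoxyphenyl]-5,7-dihydroxy-6,8-dimethoxy-4H-chromen-4-one
Product: 16 2-[3,5-bis(benzyloxy)-4-methoxyphenyl]-5-hydroxy-6,7,8-trimethoxy-4H-chromen-4-one
Conditions: MeI (1.1 equiv), K2CO3, acetone, rt
Reagents that add atoms: iodomethane, CI
Why: Selective Williamson methylation; the 7-hydroxyl is the acidic, vinylogous-acid phenol, whereas the 5-hydroxyl is held in a hydrogen bond to the C4 carbonyl and should stay free with one equivalent of electrophile.

Step 11
Reactants: 16 2-[3,5-bis(benzyloxy)-4-methoxyphenyl]-5-hydroxy-6,7,8-trimethoxy-4H-chromen-4-one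
Product: 17 Gardenin E, 2-(3,5-dihydroxy-4-methoxyphenyl)-5-hydroxy-6,7,8-trimethoxy-4H-chromen-4-one
Conditions: H2 (1 atm), 10 % Pd/C, EtOAc–MeOH, rt
Reagents that add atoms: none
Why: Hydrogenolysis of aryl benzyl ethers over palladium; the chromone C2=C3 bond and the aryl methyl ethers are expected to survive at ambient pressure and temperature.

**Compound list**

1 | methyl 3,5-dihydroxy-4-methoxybenzoate | COC(=O)c1cc(O)c(OC)c(O)c1 | starting material
2 | methyl 3,5-bis(benzyloxy)-4-methoxybenzoate | COC(=O)c1cc(OCc2ccccc2)c(OC)c(OCc2ccccc2)c1 | intermediate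
3 | [3,5-bis(benzyloxy)-4-methoxyphenyl]methanol | OCc1cc(OCc2ccccc2)c(OC)c(OCc2ccccc2)c1 | intermediate
4 | 3,5-bis(benzyloxy)-4-methoxybenzaldehyde | O=Cc1cc(OCc2ccccc2)c(OC)c(OCc2ccccc2)c1 | intermediate
5 | diethyl [2-(methoxy(methyl)amino)-2-oxoethyl]phosphonate | CCOP(=O)(CC(=O)N(C)OC)OCC | starting material
6 | (E)-3-[3,5-bis(benzyloxy)-4-methoxyphenyl]-N-methoxy-N-methylprop-2-enamide | CON(C)C(=O)/C=C/c1cc(OCc2ccccc2)c(OC)c(OCc2ccccc2)c1 | intermediate
7 | methyl methoxyacetate | COCC(=O)OC | starting material
8 | methyl 2,4-dimethoxy-3-oxobutanoate (racemic) | COCC(=O)C(OC)C(=O)OC | intermediate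
9 | N-methoxy-N-methylacetamide | CC(=O)N(C)OC | starting material
10 | methyl 2,4-dimethoxy-3,5-dioxohexanoate (mixture of epimers and enol forms) | COC(=O)C(OC)C(=O)C(OC)C(C)=O | intermediate
11 | methyl (E)-9-[3,5-bis(benzyloxy)-4-methoxyphenyl]-2,4-dimethoxy-3,5,7-trioxonon-8-enoate (mixture of epimers and enol forms) | COC(=O)C(OC)C(=O)C(OC)C(=O)CC(=O)/C=C/c1cc(OCc2ccccc2)c(OC)c(OCc2ccccc2)c1 | intermediate
12 | 2-[(E)-3-[3,5-bis(benzyloxy)-4-methoxyphenyl]prop-2-enoyl]-4,6-dimethoxycyclohexane-1,3,5-trione (mixture of stereoisomers and enol forms; not isolated) | COC1C(=O)C(OC)C(=O)C(C(=O)/C=C/c2cc(OCc3ccccc3)c(OC)c(OCc3ccccc3)c2)C1=O | intermediate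
13 | (E)-3-[3,5-bis(benzyloxy)-4-methoxyphenyl]-1-(2,4,6-trihydroxy-3,5-dimethoxyphenyl)prop-2-en-1-one | COc1c(O)c(OC)c(O)c(C(=O)/C=C/c2cc(OCc3ccccc3)c(OC)c(OCc3ccccc3)c2)c1O | intermediate
14 | 2-[3,5-bis(benzyloxy)-4-methoxyphenyl]-5,7-dihydroxy-6,8-dimethoxychroman-4-one (racemic; not isolated) | COc1c(O)c(OC)c2OC(c3cc(OCc4ccccc4)c(OC)c(OCc4ccccc4)c3)CC(=O)c2c1O | intermediate
15 | 2-[3,5-bis(benzyloxy)-4-methoxyphenyl]-5,7-dihydroxy-6,8-dimethoxy-4H-chromen-4-one | COc1c(O)c(OC)c2oc(-c3cc(OCc4ccccc4)c(OC)c(OCc4ccccc4)c3)cc(=O)c2c1O | intermediate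
16 | 2-[3,5-bis(benzyloxy)-4-methoxyphenyl]-5-hydroxy-6,7,8-trimethoxy-4H-chromen-4-one | COc1c(OC)c(OC)c2oc(-c3cc(OCc4ccccc4)c(OC)c(OCc4ccccc4)c3)cc(=O)c2c1O | intermediate
17 | Gardenin E, 2-(3,5-dihydroxy-4-methoxyphenyl)-5-hydroxy-6,7,8-trimethoxy-4H-chromen-4-one (achiral) | COc1c(O)cc(-c2cc(=O)c3c(O)c(OC)c(OC)c(OC)c3o2)cc1O | target

**Step count and risks**

Total steps: 11. Longest linear sequence: 9 steps (1, 2, 3, 4, 7, 8, 9, 10, 11, from compound 1). The polyketide branch (steps 5 and 6) joins at step 7.

Steps most likely to fail: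

1. Step 8 (Proposed new method). Methoxide may fragment the non-enolised α-methoxy β-keto ester by retro-Claisen cleavage, the chain may rest as the lactone without onward C-acylation, or the electron-rich polyphenolate may be oxidised by air. The fallback builds ring A from an existing arene by known chemistry; it sets out from 4 and comes back at 17. Claisen–Schmidt condensation of 4 with 1-(2-hydroxy-3,4,5,6-tetramethoxyphenyl)ethanone F1 (KOH, EtOH, rt) should give (E)-3-[3,5-bis(benzyloxy)-4-methoxyphenyl]-1-(2-hydroxy-3,4,5,6-tetramethoxyphenyl)prop-2-en-1-one F2. Iodine in DMSO at 110 °C should close this to 2-[3,5-bis(benzyloxy)-4-methoxyphenyl]-5,6,7,8-tetramethoxy-4H-chromen-4-one F3. BCl3 in CH2Cl2 (−78 → 0 °C) should then cleave both benzyl ethers and, by chelation to the C4 carbonyl, the C5 methyl ether alone among the methoxy groups, giving 17.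

2. Step 7. The terminal carbanion may add in conjugate fashion to the cinnamoyl amide, or the third deprotonation may be incomplete so that the less basic internal sites or the enolate oxygens are acylated. The fallback lowers the charge to a dianion by tying C1–C5 into a pyranone; it sets out from 10 and comes back at 11. Enol-lactonisation of 10 (DBU, toluene, reflux) should give 4-hydroxy-3,5-dimethoxy-6-methyl-2H-pyran-2-one F4. Its dianion (LDA, 2.2 equiv, THF, −78 °C), formed at the hydroxyl and the 6-methyl group, should be acylated by 6 to give 6-[(E)-4-[3,5-bis(benzyloxy)-4-methoxyphenyl]-2-oxobut-3-en-1-yl]-4-hydroxy-3,5-dimethoxy-2H-pyran-2-one F5. Mg(OMe)2 in MeOH at reflux should open the lactone to 11, which in this variant is not isolated and is carried by the same alkoxide medium into step 8.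

3. Step 6. The strongly basic γ-carbanion may take a proton from the acetyl group of the amide, or acylation may occur on oxygen, returning 8. The fallback reaches the same oxidation level by aldol addition and oxidation; it sets out from 8 and comes back at 10. The dianion of 8 (LDA, 2.2 equiv, THF, −78 °C) should add to acetaldehyde, an electrophile that reacts faster than it is enolised, to give methyl 5-hydroxy-2,4-dimethoxy-3-oxohexanoate F6 as a mixture of diastereomers. Dess–Martin periodinane (CH2Cl2, rt) should oxidise the secondary alcohol to give 10.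

**Further compounds**

F1 | step 8 | 1-(2-hydroxy-3,4,5,6-tetramethoxyphenyl)ethanone | CC(=O)c1c(O)c(OC)c(OC)c(OC)c1OC
F2 | step 8 | (E)-3-[3,5-bis(benzyloxy)-4-methoxyphenyl]-1-(2-hydroxy-3,4,5,6-tetramethoxyphenyl)prop-2-en-1-one | COc1c(OC)c(OC)c(O)c(C(=O)/C=C/c2cc(OCc3ccccc3)c(OC)c(OCc3ccccc3)c2)c1OC
F3 | step 8 | 2-[3,5-bis(benzyloxy)-4-methoxyphenyl]-5,6,7,8-tetramethoxy-4H-chromen-4-one | COc1c(OC)c(OC)c2oc(-c3cc(OCc4ccccc4)c(OC)c(OCc4ccccc4)c3)cc(=O)c2c1OC
F4 | step 7 | 4-hydroxy-3,5-dimethoxy-6-methyl-2H-pyran-2-one | COc1c(C)oc(=O)c(OC)c1O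
F5 | step 7 | 6-[(E)-4-[3,5-bis(benzyloxy)-4-methoxyphenyl]-2-oxobut-3-en-1-yl]-4-hydroxy-3,5-dimethoxy-2H-pyran-2-one | COc1c(CC(=O)/C=C/c2cc(OCc3ccccc3)c(OC)c(OCc3ccccc3)c2)oc(=O)c(OC)c1O
F6 | step 6 | methyl 5-hydroxy-2,4-dimethoxy-3-oxohexanoate (mixture of diastereomers) | COC(=O)C(OC)C(=O)C(OC)C(C)O
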